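**Strategy.** The route rests on cutting the O1–C8a aryl ether bond of ring C. The feature exploited is that this bond joins ring A to the benzylic carbinol carbon C2, and that ring A carries a chlorine para to the geranyl group, so the arene is symmetric until C4a is formylated. A palladium-catalysed intramolecular O-arylation closes ring C in one operation and leaves the C2–O bond, and hence the S configuration set by ketone reduction, untouched. Its precursor is an open-chain (1S)-1-phenylpropane-1,3-diol whose C3 hydroxyl is silylated and whose C3 bears a 2-chloro-5-geranyl-4,6-bis(methoxymethoxy)phenyl ring; C4 is re-oxidised afterwards.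

Key step: step 7

Remark: geranyl stands for (2E)-3,7-dimethylocta-2,6-dien-1-yl and ring positions follow flavan numbering; the aldol in step 4 is not stereocontrolled, so 10 and 11 are racemic and 12 to 14 are carried as both epimers at the carbon that becomes C4, a centre erased by the oxidation in step 9.

Step 1
Reactants: 1 5-chlororesorcinol
Product: 2 1-chloro-3,5-bis(methoxymethoxy)benzene
Conditions: NaH, MOMCl, DMF, 0 °C → rt
Reagents that add atoms: chloromethyl methyl ether (MOMCl), COCCl
Why: Double Williamson-type O-alkylation of the phenoxides should give the bis-acetal, whose oxygens later steer both ring metalations.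

Step 2
Reactants: 2 1-chloro-3,5-bis(methoxymethoxy)benzene; 3 geranyl bromide
Product: 5 5-chloro-2-geranyl-1,3-bis(methoxymethoxy)benzene, via aryllithium 4 (not isolated)
Conditions: n-BuLi, THF–hexane, −20 → 0 °C; CuBr·SMe2 (10 mol%), then 3, −20 °C → rt
Reagents that add atoms: none
Why: Directed ortho-metalation, in which chelation by both MOM groups should place lithium between them (para to chlorine, so this anion cannot lose LiCl), followed by copper-catalysed allylic substitution at the primary carbon of 3, which should keep the E alkene and avoid the SN2′ isomer.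

Step 3
Reactants: 5 5-chloro-2-geranyl-1,3-bis(methoxymethoxy)benzene
Product: 7 2-chloro-5-geranyl-4,6-bis(methoxymethoxy)benzaldehyde, via aryllithium 6 (not isolated)
Conditions: s-BuLi, THF, −78 °C; DMF, −78 → −20 °C; aq. NH4Cl
Reagents that add atoms: N,N-dimethylformamide (DMF), CN(C)C=O
Why: The two remaining ring hydrogens are equivalent and each lies between Cl and an OMOM group, so directed ortho-metalation has a single outcome, the ortho-chloro aryllithium should resist LiCl loss at −78 °C, and DMF formylates it.

Step 4
Reactants: 7 2-chloro-5-geranyl-4,6-bis(methoxymethoxy)benzaldehyde; 8 acetophenone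
Product: 10 rac-3-[2-chloro-5-geranyl-4,6-bis(methoxymethoxy)phenyl]-3-hydroxy-1-phenylpropan-1-one, via lithium enolate 9 (not isolated)
Conditions: LiN(i-Pr)2, THF, −78 °C, 8; then 7, −78 °C; aq. NH4Cl at −78 °C
Reagents that add atoms: none
Why: Directed aldol addition of the preformed lithium enolate to a non-enolisable aldehyde, quenched cold so that neither retro-aldol cleavage nor dehydration sets in; the new carbinol centre is left uncontrolled because it is oxidised later.

Step 5
Reactants: 10 rac-3-[2-chloro-5-geranyl-4,6-bis(methoxymethoxy)phenyl]-3-hydroxy-1-phenylpropan-1-one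
Product: 11 rac-3-(tert-butyldimethylsilyloxy)-3-[2-chloro-5-geranyl-4,6-bis(methoxymethoxy)phenyl]-1-phenylpropan-1-one
Conditions: TBSOTf, 2,6-lutidine, CH2Cl2, −78 → −20 °C
Reagents that add atoms: tert-butyldimethylsilyl trifluoromethanesulfonate (TBSOTf), CC(C)(C)[Si](C)(C)OS(=O)(=O)C(F)(F)F
Why: Silylation of a hindered secondary alcohol with a silyl triflate and a hindered base should be fast at low temperature, outrunning dehydration and leaving the aryl MOM ethers intact.

Step 6
Reactants: 11 rac-3-(tert-butyldimethylsilyloxy)-3-[2-chloro-5-geranyl-4,6-bis(methoxymethoxy)phenyl]-1-phenylpropan-1-one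
Product: 12 (1S,3RS)-3-(tert-butyldimethylsilyloxy)-3-[2-chloro-5-geranyl-4,6-bis(methoxymethoxy)phenyl]-1-phenylpropan-1-ol
Conditions: (R)-2-methyl-CBS-oxazaborolidine (20 mol%), catecholborane, toluene, −78 → −40 °C; MeOH quench
Reagents that add atoms: none
Why: Corey–Bakshi–Shibata reduction, in which the (R)-oxazaborolidine (phenyl as the large group, the methylene chain as the small one) should deliver hydride to the face that gives the S carbinol, while catecholborane as the stoichiometric hydride source leaves the geranyl alkenes unhydroborated.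

Step 7
Reactants: 12 (1S,3RS)-3-(tert-butyldimethylsilyloxy)-3-[2-chloro-5-geranyl-4,6-bis(methoxymethoxy)phenyl]-1-phenylpropan-1-ol
Product: 13 (2S,4RS)-4-(tert-butyldimethylsilyloxy)-6-geranyl-5,7-bis(methoxymethoxy)flavan
Conditions: Pd(OAc)2 (5 mol%), 2-(di-tert-butylphosphino)-1,1′-binaphthyl (6 mol%), Cs2CO3, degassed toluene, 80 °C
Reagents that add atoms: none
Why: Zerovalent palladium, formed in the flask from Pd(OAc)2 and the phosphine, inserts into the C8a–Cl bond, the C2 hydroxyl binds to the divalent palladium centre and is deprotonated by Cs2CO3, and C–O reductive elimination from the resulting seven-membered aryl palladium alkoxide forges O1–C8a. The closest known reaction type is the palladium-catalysed intramolecular etherification of aryl halides with secondary alcohols that gives chromans. Ring C closes as a six-membered ring by intramolecular O-arylation, palladium being extruded from the seven-membered metallacycle. No stereocentre is created and the C2–O bond is never broken, so the S configuration installed in step 6 should be carried through. The step needs reductive elimination to outrun β-hydride elimination of the benzylic alkoxide, which the bulky electron-rich di-tert-butyl biaryl phosphine secures, while regiochemistry is trivial because ring A holds a single C–Cl bond and both ether oxygens sit meta to C8a, where they do not deactivate it by resonance. The C4 silyl ether rules out retro-aldol cleavage or dehydration under base, and the weak, poorly soluble carbonate keeps free alkoxide, and with it silyl migration from the C4 oxygen to the C2 oxygen, to a minimum.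

Step 8
Reactants: 13 (2S,4RS)-4-(tert-butyldimethylsilyloxy)-6-geranyl-5,7-bis(methoxymethoxy)flavan
Product: 14 (2S,4RS)-6-geranyl-5,7-bis(methoxymethoxy)flavan-4-ol
Conditions: TBAF, THF, 0 °C → rt
Reagents that add atoms: none
Why: Fluoride-driven desilylation runs under non-acidic conditions, so the easily ionised 4-oxygenated flavan and the MOM ethers should survive.

Step 9
Reactants: 14 (2S,4RS)-6-geranyl-5,7-bis(methoxymethoxy)flavan-4-ol
Product: 15 (2S)-6-geranyl-5,7-bis(methoxymethoxy)flavan-4-one
Conditions: Dess–Martin periodinane, pyridine, CH2Cl2, 0 °C → rt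
Reagents that add atoms: none
Why: Dess–Martin oxidation of the secondary benzylic alcohol should merge both C4 epimers into one ketone under buffered, non-basic conditions that neither open ring C nor touch C2 or the alkenes.

Step 10
Reactants: 15 (2S)-6-geranyl-5,7-bis(methoxymethoxy)flavan-4-one
Product: 16 (2S)-6-geranyl-5,7-dihydroxyflavan-4-one (target)
Conditions: 3 M aq. HCl, MeOH, 40 °C
Reagents that add atoms: none
Why: Acid-catalysed acetal exchange with methanol should remove both aryl MOM ethers, and the mild temperature and short exposure are chosen to spare the geranyl chain and the C2 configuration.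

**Compound list**

1 | 5-chlororesorcinol | Oc1cc(O)cc(Cl)c1 | starting material
2 | 1-chloro-3,5-bis(methoxymethoxy)benzene | COCOc1cc(Cl)cc(OCOC)c1 | intermediate
3 | geranyl bromide, (2E)-1-bromo-3,7-dimethylocta-2,6-diene | CC(C)=CCC/C(C)=C/CBr | starting material
4 | [4-chloro-2,6-bis(methoxymethoxy)phenyl]lithium | [Li]c1c(OCOC)cc(Cl)cc1OCOC | intermediate
5 | 5-chloro-2-geranyl-1,3-bis(methoxymethoxy)benzene | COCOc1cc(Cl)cc(OCOC)c1C/C=C(\C)CCC=C(C)C | intermediate
6 | [2-chloro-5-geranyl-4,6-bis(methoxymethoxy)phenyl]lithium | [Li]c1c(Cl)cc(OCOC)c(C/C=C(\C)CCC=C(C)C)c1OCOC | intermediate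
7 | 2-chloro-5-geranyl-4,6-bis(methoxymethoxy)benzaldehyde | O=Cc1c(Cl)cc(OCOC)c(C/C=C(\C)CCC=C(C)C)c1OCOC | intermediate
8 | acetophenone | CC(=O)c1ccccc1 | starting material
9 | lithium 1-phenylethenolate | [Li]OC(=C)c1ccccc1 | intermediate
10 | rac-3-[2-chloro-5-geranyl-4,6-bis(methoxymethoxy)phenyl]-3-hydroxy-1-phenylpropan-1-one | O=C(CC(O)c1c(Cl)cc(OCOC)c(C/C=C(\C)CCC=C(C)C)c1OCOC)c1ccccc1 | intermediate
11 | rac-3-(tert-butyldimethylsilyloxy)-3-[2-chloro-5-geranyl-4,6-bis(methoxymethoxy)phenyl]-1-phenylpropan-1-one | CC(C)(C)[Si](C)(C)OC(CC(=O)c1ccccc1)c1c(Cl)cc(OCOC)c(C/C=C(\C)CCC=C(C)C)c1OCOC | intermediate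
12 | (1S,3RS)-3-(tert-butyldimethylsilyloxy)-3-[2-chloro-5-geranyl-4,6-bis(methoxymethoxy)phenyl]-1-phenylpropan-1-ol, both C3 epimers | CC(C)(C)[Si](C)(C)OC(C[C@@H](c1ccccc1)O)c1c(Cl)cc(OCOC)c(C/C=C(\C)CCC=C(C)C)c1OCOC | intermediate
13 | (2S,4RS)-4-(tert-butyldimethylsilyloxy)-6-geranyl-5,7-bis(methoxymethoxy)flavan, both C4 epimers | CC(C)(C)[Si](C)(C)OC1C[C@@H](c2ccccc2)Oc2cc(OCOC)c(C/C=C(\C)CCC=C(C)C)c(OCOC)c21 | intermediate
14 | (2S,4RS)-6-geranyl-5,7-bis(methoxymethoxy)flavan-4-ol, both C4 epimers | OC1C[C@@H](c2ccccc2)Oc2cc(OCOC)c(C/C=C(\C)CCC=C(C)C)c(OCOC)c21 | intermediate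
15 | (2S)-6-geranyl-5,7-bis(methoxymethoxy)flavan-4-one | O=C1C[C@@H](c2ccccc2)Oc2cc(OCOC)c(C/C=C(\C)CCC=C(C)C)c(OCOC)c21 | intermediate
16 | (2S)-6-geranyl-5,7-dihydroxyflavan-4-one | CC(C)=CCC/C(C)=C/Cc1c(O)cc2c(c1O)C(=O)C[C@@H](c1ccccc1)O2 | target

**Step count.** Total: 10 steps. Longest linear sequence: 10 steps (1 to 16).

**Steps most likely to fail**

Step 7. β-Hydride elimination from the palladium alkoxide, which would oxidise the C2 carbinol and return the arene dechlorinated, may outpace C–O reductive elimination; silyl migration to the C2 oxygen would lead to the same loss. The fallback closes ring C at the other end of the ether, forming O1–C2 by a Mitsunobu displacement with inversion, so that no palladium alkoxide is involved. It sets out from ketone 11. Reduction with the (S)-oxazaborolidine and catecholborane should give the (1R)-configured alcohol F1. Miyaura borylation of its C–Cl bond (Pd(OAc)2, XPhos, B2pin2, KOAc, dioxane, 100 °C) should give the aryl pinacol boronate F2. Oxidation with NaBO3·4H2O in THF–water should give the phenol F3. PPh3 and DIAD in THF at 0 °C should then close ring C with inversion at the carbinol, turning 1R into 2S, and the route is rejoined at flavan 13.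

Step 2. Lithiation may leak to the position flanked by chlorine and one OMOM group, whose anion would lose LiCl to an aryne, and allylation may leak to the SN2′ mode. The fallback fixes the position with a halogen instead of with the base. It sets out from 1. Iodination between the hydroxyls (I2, NaHCO3, THF–water, 0 °C) should give 5-chloro-2-iodoresorcinol F4. NaH and MOMCl in DMF should give 5-chloro-2-iodo-1,3-bis(methoxymethoxy)benzene F5. Iodine–lithium exchange (n-BuLi, THF, −78 °C, C–Cl untouched) should deliver a single regioisomer and rejoins the route at aryllithium 4, after which the copper-catalysed geranylation of step 2 follows unchanged.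

Step 10. Under protic acid a freed phenol may add to the proximal alkene of the geranyl chain (chroman formation), or ring C may open and erode the C2 configuration. The fallback exchanges the protecting groups and then cleaves with fluoride, so that no Brønsted acid is used. It sets out from 15. TESOTf and 2,2′-bipyridyl in CH2Cl2 at 0 °C should convert both aryl MOM ethers into triethylsilyl ethers, giving (2S)-6-geranyl-5,7-bis(triethylsilyloxy)flavan-4-one F6. TBAF buffered with AcOH in THF at 0 °C should release both phenols and rejoin the route at target 16.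

**Further compounds**

F1 | step 7 | (1R,3RS)-3-(tert-butyldimethylsilyloxy)-3-[2-chloro-5-geranyl-4,6-bis(methoxymethoxy)phenyl]-1-phenylpropan-1-ol | CC(C)(C)[Si](C)(C)OC(C[C@H](c1ccccc1)O)c1c(Cl)cc(OCOC)c(C/C=C(\C)CCC=C(C)C)c1OCOC
F2 | step 7 | (1R,3RS)-3-(tert-butyldimethylsilyloxy)-3-[5-geranyl-4,6-bis(methoxymethoxy)-2-(4,4,5,5-tetramethyl-1,3,2-dioxaborolan-2-yl)phenyl]-1-phenylpropan-1-ol | CC(C)(C)[Si](C)(C)OC(C[C@H](c1ccccc1)O)c1c(B2OC(C)(C)C(C)(C)O2)cc(OCOC)c(C/C=C(\C)CCC=C(C)C)c1OCOC
F3 | step 7 | (1R,3RS)-3-(tert-butyldimethylsilyloxy)-3-[5-geranyl-2-hydroxy-4,6-bis(methoxymethoxy)phenyl]-1-phenylpropan-1-ol | CC(C)(C)[Si](C)(C)OC(C[C@H](c1ccccc1)O)c1c(O)cc(OCOC)c(C/C=C(\C)CCC=C(C)C)c1OCOC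
F4 | step 2 | 5-chloro-2-iodobenzene-1,3-diol | Oc1cc(Cl)cc(O)c1I
F5 | step 2 | 5-chloro-2-iodo-1,3-bis(methoxymethoxy)benzene | COCOc1cc(Cl)cc(OCOC)c1I
F6 | step 10 | (2S)-6-geranyl-5,7-bis(triethylsilyloxy)flavan-4-one | CC[Si](CC)(CC)Oc1cc2c(c(O[Si](CC)(CC)CC)c1C/C=C(\C)CCC=C(C)C)C(=O)C[C@@H](c1ccccc1)O2
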